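# Proposed synthesis of CNP0157156.2 (target 38) by aryne insertion into dibenzyl malonate

## Analysis of the target

Target 38 is a 3,4-dihydroisocoumarin in which C1 is the lactone carbonyl, O2 the ring oxygen, C3 a hemiketal carbon bearing a hydroxyl group and a CH2O arm, and C4 a benzylic methine bearing a methyl group; the arm is esterified by ring B, a hexasubstituted 2,4-dihydroxy-3,5,6-trimethylbenzoic acid. Ring A (C4a to C8a) is pentasubstituted, with methyl at C5, methoxy at C6, a free phenol at C8 and hydrogen only at C7. The two stereocentres are neighbours, (3R) and (4S), with the C4 methyl trans to the C3 hydroxyl and cis to the CH2O arm. Only C4 has to be set kinetically: C3 opens and closes through the keto acid, so it should settle as the anomer with an axial hydroxyl trans to the C4 methyl, which the peri C5 methyl holds pseudo-axial. The sensitive points are the lactol (loss of water would give a flat isocoumarin and erase both centres), the C4 hydrogen (benzylic and α to the C3 carbonyl in every open-chain intermediate) and the two electron-rich phenol rings. The acyl carbon of ring B is shielded on both sides, so its ester is better formed at the alkyl carbon than at the carbonyl. The main difficulty is ring A, where C4a and C8a carry two different carbon substituents side by side, each with a further ortho neighbour. That adjacency is what the strategy rests on: the bonds C4a–C4 and C8a–C1 are formed together across a C4a–C8a aryne, and the C8 oxygen beside C8a decides which carbon receives which substituent.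

## Retrosynthetic reasoning

**Lactol, O2–C3.** Target 38 is the cyclic form of keto acid 37, so the O2–C3 bond is cut first. Keto acid 37 is in turn the product of removing four benzyl groups from ester 36. The lactol therefore never has to survive a reagent, all protecting groups fall in one neutral operation, and C3 sets itself by equilibration.

**Ester, CH2–O.** Ester 36 is cut between the CH2 carbon and the carboxylate oxygen, giving bromomethyl ketone 27 and acid 34 (used as its caesium salt 35). The cut is made at the sp3 carbon because the carbonyl of 34 is flanked by two ortho substituents and would resist acylation of an alcohol; an SN2 displacement by the carboxylate oxygen is indifferent to that crowding. It also divides the molecule into two halves of similar size.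

**C3–CH2.** Bromomethyl ketone 27 comes from acid 24 by a one-carbon diazo homologation through diazoketone 26. This brings in the last skeletal carbon without a strong base touching the C4 centre.

**C4–CH3.** Acid 24 is traced to imide 22 and, by removal of the methyl group, to imide 20, which is acid 17 joined to oxazolidinone 18. The methyl is introduced last because the arylacetic acid 17 has no stereocentre to protect and a methyl electrophile is the smallest possible partner for a crowded enolate. The forward reaction has to control one face of that enolate.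

**Ester differentiation.** Acid 17 arises from diester 16 by hydrolysis of the aliphatic ester only. The two esters of 16 differ sharply in hindrance, so no extra protecting-group step is spent on telling them apart.

**Key disconnection, C4a–C4 and C8a–C1.** Diester 16 is cut at both bonds at once, giving silyl triflate 12 and dibenzyl malonate 13. Forming either bond alone would mean a substitution on an already tetrasubstituted ring with a directing problem; the aryne 14 takes both carbons in one step, and its orientation is fixed by the C8 benzyloxy group. The forward step must deliver the malonate carbon to C4a and the acyl group to C8a.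

**Aryne precursor.** Silyl triflate 12 comes from bromophenol 8 by silyl migration from oxygen to carbon and triflation. Bromophenol 8 comes from phenol 7 by bromination ortho to the hydroxyl. Phenol 7 is the oxidation product of aldehyde 5, which is reached from 4-methylresorcinol 1 by formylation (aldehyde 3), methylation of the 4-hydroxyl (aldehyde 4) and benzylation. Each of these is a substitution whose position is set by the existing hydroxyl groups.

**Ring B.** Acid 34 comes from methyl ester 33, the dibenzyl ether of ester 32. Ester 32 differs from the commercial benzoate 28 by one methyl group at the only free ring position, installed by formylation to aldehyde 30 and reduction.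

## Alternatives that were turned down

**Alternative 1: benzannulation of ring B.** The disconnection cuts C1''–C2'', C3''–C4'' and C4''–C5'' of ring B. In the forward sense the vinyl diazo ketoester A1 undergoes a photochemical Wolff rearrangement, its ketene function adds to the siloxyalkyne A2 in a [2+2] sense, and four-ring opening followed by 6π closure gives the phenol A3.
- For: a hexasubstituted arene is assembled with complete regiocontrol in one operation, its two phenols emerge differentiated, and its benzyl ester is cleaved by hydrogenolysis, so the forcing hydrolysis of step 16 is avoided. On that last point it is stronger than the chosen route.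
- Against: ring B is the easy half of the molecule. Ester 32 is two steps from commercial 28, which already has every substituent but one methyl, and in 28 only one position is free, so regiocontrol is not in question. A1 and A2 each need their own preparation, and a cascade that builds a fully substituted ring from a hindered ketene is likely to be slow.
- Comparison: the key step of this alternative leaves ring A, C4 and the lactol untouched. The chosen strategy spends its main step on the adjacent C4a and C8a substituents, where the real difficulty lies.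

**Alternative 2: oxygen insertion into an indanone.** The disconnection treats O2 as inserted between C1 and C3 of a five-membered ketol and cuts C1–O2 and O2–C3. In the forward sense a periodate-type cleavage of the ketol A4 between its carbonyl and carbinol carbons frees a carboxyl group and the C3 ketone, which close to the benzylated lactol A5.
- For: the C3 carbonyl stays masked as a tertiary carbinol until the end, so C4 is never α to a free ketone during a basic step. Here it is stronger than the chosen route, in which 27 and 36 are enolisable. It also needs no diazomethane.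
- Against: A4 contains the same pentasubstituted ring A, so the substitution problem is only moved into an indanone synthesis. Its C2 needs a hydroxyl and a hydroxymethyl group placed next to the stereocentre, and that C2 centre is built only to be destroyed. Enantiocontrol at the benzylic carbon of an indanone is less routine than an auxiliary alkylation. The oxidant also meets three electron-rich benzyloxyarenes.
- Comparison: the chosen strategy reaches the ring A core with both carbon substituents in one step from an arene made by simple substitutions, and accepts a more delicate endgame in return.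

**Alternative 3: Diels–Alder benzannulation of ring A.** The disconnection cuts C4a–C5 and C8–C8a. In the forward sense the electron-rich diene A6 adds to the chiral ynoate A7 with its nucleophilic terminus at the β-carbon, and the adduct aromatises by loss of one methoxy group and the silyl group to give the salicylate A8.
- For: ring A arrives complete, with the C8 phenol free, the C6 methoxy and C5 methyl in place, and the C4 centre and the C3 oxygenation carried in from the ynoate. No auxiliary has to work on a crowded arene, and this could be shorter than steps 1 to 12. On convergence it is the stronger plan.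
- Against: the C4a–C5 bond must form between a methyl-bearing diene terminus and an alkyne carbon carrying a branched substituent, which calls for heat. The propargylic hydrogen at the stereocentre of A7 is acidic, so the centre is at risk through alkyne–allene isomerisation. A6 is hydrolytically labile and A7 needs a multistep enantioselective synthesis. Afterwards a secondary alcohol must be oxidised next to the benzylic centre, and a primary alcohol acylated by the hindered ring B acid.
- Comparison: the chosen key step is an addition to a planar aryne whose orientation depends on one alkoxy group, and its substrate is a stable arene; it is less convergent but easier to predict.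

Key step: step 7

Assumption: C3 is a hemiketal carbon that equilibrates through keto acid 37, and the (3R) anomer of 38 (hydroxyl axial, trans to the pseudo-axial C4 methyl) is taken to be the one favoured at equilibrium.

## Route

**Ring A and the aryne precursor**

Step 1
Reactants: 1 4-methylresorcinol
Product: 3 2,4-dihydroxy-5-methylbenzaldehyde, via iminium chloride 2 (not isolated)
Conditions: POCl3, DMF, MeCN, 0 °C to rt; then H2O, 50 °C
Reagents that add atoms: N,N-dimethylformamide, CN(C)C=O (formyl carbon); water, O (formyl oxygen)
Why: Vilsmeier–Haack formylation; the chloroiminium ion should attack para to one hydroxyl and ortho to the other, not the crowded position between them, and water hydrolyses iminium salt 2 to the aldehyde.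

Step 2
Reactants: 3 2,4-dihydroxy-5-methylbenzaldehyde
Product: 4 2-hydroxy-4-methoxy-5-methylbenzaldehyde
Conditions: MeI, KHCO3, DMF, 40 °C
Reagents that add atoms: iodomethane, CI
Why: Williamson ether synthesis; the 2-hydroxyl is held in a hydrogen bond to the formyl group, so the weak base should ionise only the more acidic 4-hydroxyl para to the aldehyde.

Step 3
Reactants: 4 2-hydroxy-4-methoxy-5-methylbenzaldehyde
Product: 5 2-(benzyloxy)-4-methoxy-5-methylbenzaldehyde
Conditions: BnBr, K2CO3, DMF, 60 °C
Reagents that add atoms: benzyl bromide, BrCc1ccccc1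
Why: Williamson benzylation of the remaining chelated phenol under more forcing conditions; no other nucleophilic site is present.

Step 4
Reactants: 5 2-(benzyloxy)-4-methoxy-5-methylbenzaldehyde
Product: 7 2-(benzyloxy)-4-methoxy-5-methylphenol, via aryl formate 6 (not isolated)
Conditions: mCPBA, CH2Cl2, 0 °C to rt; aq. NaHCO3 wash; then K2CO3 (cat.), MeOH, rt
Reagents that add atoms: 3-chloroperoxybenzoic acid, O=C(OO)c1cccc(Cl)c1
Why: Baeyer–Villiger (Dakin-type) oxidation; the aryl group, made electron-rich by its ortho and para alkoxy groups, migrates in preference to hydrogen, and formate 6 is cleaved by methanolysis.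

Step 5
Reactants: 7 2-(benzyloxy)-4-methoxy-5-methylphenol
Product: 8 6-(benzyloxy)-2-bromo-4-methoxy-3-methylphenol
Conditions: NBS, i-Pr2NH (cat.), CH2Cl2, −20 to 0 °C, dark
Reagents that add atoms: N-bromosuccinimide, O=C1CCC(=O)N1Br
Why: Electrophilic aromatic bromination directed ortho by the free phenol through the hydrogen-bonded N-bromoamine; the only free ortho or para position of the hydroxyl is the one next to the methyl group, and the other free CH lies meta to it, wedged between two alkoxy groups.

Step 6
Reactants: 8 6-(benzyloxy)-2-bromo-4-methoxy-3-methylphenol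
Product: 12 2-(benzyloxy)-4-methoxy-5-methyl-6-(trimethylsilyl)phenyl trifluoromethanesulfonate, via silyl ether 9 (not isolated), via aryllithium 10 (not isolated), via lithium phenolate 11 (not isolated)
Conditions: (Me3Si)2NH, THF, 70 °C, then evaporation; n-BuLi, THF, −100 to −80 °C; Tf2O, −100 °C to rt
Reagents that add atoms: hexamethyldisilazane, C[Si](C)(C)N[Si](C)(C)C; trifluoromethanesulfonic anhydride, O=S(=O)(OS(=O)(=O)C(F)(F)F)C(F)(F)F
Why: O-silylation, bromine–lithium exchange and retro-Brook rearrangement (1,3 shift of silicon from oxygen to carbon), then triflation of the phenolate; this is the standard route to 2-silylaryl triflates, and the exchange is far faster than deprotonation of the benzyl ether.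

**Key step and the C4 stereocentre**

Step 7
Reactants: 12 2-(benzyloxy)-4-methoxy-5-methyl-6-(trimethylsilyl)phenyl trifluoromethanesulfonate; 13 dibenzyl malonate
Product: 16 benzyl 2-(benzyloxy)-6-[2-(benzyloxy)-2-oxoethyl]-4-methoxy-5-methylbenzoate, via aryne 14 (not isolated), via caesium benzocyclobutenoxide 15 (not isolated)
Conditions: 13 (2 equiv), CsF (3 equiv), MeCN, 80 °C
Reagents that add atoms: none
Why: Fluoride attacks silicon in 12 and the aryl anion expels triflate to give aryne 14, whose triple bond joins the future C4a and C8a. The caesium enolate of 13, formed with CsF as base, adds to C4a, the aryne carbon remote from the benzyloxy group, and leaves the negative charge on C8a. This aryl anion attacks one ester carbonyl of the malonate unit in a 4-exo-trig closure to benzocyclobutenoxide 15, and retro-aldol-type fragmentation of the strained ring gives the arylacetate enolate, which is protonated by further 13 to give 16. The closest known reaction type is the insertion of arynes from 2-silylaryl triflates into the C–C σ-bond of malonates and β-ketoesters (acyl-alkylation of arynes). No ring stays closed and no stereocentre is formed. The step needs regioselectivity between C4a and C8a: the inductively withdrawing C8 oxygen distorts the aryne so that C4a is the more electrophilic carbon and stabilises the charge developing at C8a, while the C5 methyl exerts only a small steric bias the other way and the C6 methoxy group is too remote to matter. It also needs acyl transfer to outrun protonation of the aryl anion, which the intramolecular closure in dry MeCN should secure, and 13 is used in excess so that 16 is not arylated again.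

Step 8
Reactants: 16 benzyl 2-(benzyloxy)-6-[2-(benzyloxy)-2-oxoethyl]-4-methoxy-5-methylbenzoate
Product: 17 2-{3-(benzyloxy)-2-[(benzyloxy)carbonyl]-5-methoxy-6-methylphenyl}acetic acid
Conditions: LiOH (1.2 equiv), THF/H2O, 0 °C to rt; then 1 M HCl
Reagents that add atoms: lithium hydroxide, [Li+].[OH-]
Why: Ester saponification by acyl–oxygen cleavage; hydroxide should attack only the unhindered aliphatic ester, because the aryl ester is flanked on both sides and twisted out of the ring plane.

Step 9
Reactants: 17 2-{3-(benzyloxy)-2-[(benzyloxy)carbonyl]-5-methoxy-6-methylphenyl}acetic acid; 18 (4S)-4-benzyl-1,3-oxazolidin-2-one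
Product: 20 benzyl 2-(benzyloxy)-6-{2-[(4S)-4-benzyl-2-oxo-1,3-oxazolidin-3-yl]-2-oxoethyl}-4-methoxy-5-methylbenzoate, via mixed pivalic anhydride 19 (not isolated)
Conditions: t-BuCOCl, Et3N, THF, −20 °C; then LiCl, 18, −20 °C to rt
Reagents that add atoms: none
Why: N-acylation of an Evans oxazolidinone through a mixed anhydride with LiCl and Et3N; the lithium-bound oxazolidinone attacks the arylacetyl carbonyl of 19, which is less hindered than the pivaloyl carbonyl.

Step 10
Reactants: 20 benzyl 2-(benzyloxy)-6-{2-[(4S)-4-benzyl-2-oxo-1,3-oxazolidin-3-yl]-2-oxoethyl}-4-methoxy-5-methylbenzoate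
Product: 22 benzyl 2-(benzyloxy)-6-{(2S)-1-[(4S)-4-benzyl-2-oxo-1,3-oxazolidin-3-yl]-1-oxopropan-2-yl}-4-methoxy-5-methylbenzoate, via sodium enolate 21 (not isolated)
Conditions: NaN(SiMe3)2, THF, −78 °C; MeI, −78 to −40 °C; then aq. NH4Cl
Reagents that add atoms: iodomethane, CI
Why: Evans asymmetric alkylation; the sodium-chelated Z-enolate 21 is shielded on one face by the benzyl group of the (4S)-auxiliary, so iodomethane should enter from the other face and give the (S) configuration at the future C4. The hindered aryl ester should not be attacked at −78 °C.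

Step 11
Reactants: 22 benzyl 2-(benzyloxy)-6-{(2S)-1-[(4S)-4-benzyl-2-oxo-1,3-oxazolidin-3-yl]-1-oxopropan-2-yl}-4-methoxy-5-methylbenzoate
Product: 24 (2S)-2-{3-(benzyloxy)-2-[(benzyloxy)carbonyl]-5-methoxy-6-methylphenyl}propanoic acid, via lithium peroxycarboxylate 23 (not isolated)
Conditions: LiOH, H2O2, THF/H2O, 0 °C; Na2SO3; then 1 M HCl
Reagents that add atoms: hydrogen peroxide, OO
Why: Hydroperoxide cleavage of the N-acyl oxazolidinone; the weakly basic, strongly nucleophilic hydroperoxide attacks the exocyclic carbonyl, so the α-aryl centre should not epimerise, and sulfite reduces peroxycarboxylate 23 to the acid.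

Step 12
Reactants: 24 (2S)-2-{3-(benzyloxy)-2-[(benzyloxy)carbonyl]-5-methoxy-6-methylphenyl}propanoic acid
Product: 27 benzyl 2-(benzyloxy)-6-[(2S)-4-bromo-3-oxobutan-2-yl]-4-methoxy-5-methylbenzoate, via mixed carbonic anhydride 25 (not isolated), via diazoketone 26 (not isolated)
Conditions: i-BuOCOCl, N-methylmorpholine, THF, −15 °C; CH2N2, Et2O, 0 °C; N2 purge; 48% aq. HBr, −10 °C
Reagents that add atoms: diazomethane, C=[N+]=[N-]; hydrogen bromide, Br
Why: Acylation of diazomethane by a mixed carbonic anhydride, as in the first stage of an Arndt–Eistert homologation, then protonation of diazoketone 26 and SN2 displacement of N2 by bromide. No strong base is used, so the C4 centre should be retained.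

**Ring B**

Step 13
Reactants: 28 methyl 2,4-dihydroxy-3,6-dimethylbenzoate
Product: 30 methyl 3-formyl-4,6-dihydroxy-2,5-dimethylbenzoate, via α-chloro ether 29 (not isolated)
Conditions: Cl2CHOMe, TiCl4, CH2Cl2, 0 °C to rt; then H2O
Reagents that add atoms: dichloromethyl methyl ether, COC(Cl)Cl (formyl carbon); water, O (formyl oxygen)
Why: Rieche formylation; the single free ring position is ortho to one hydroxyl and para to the other, and TiCl4 bound to the phenol delivers the electrophile there before water hydrolyses chloro ether 29.

Step 14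
Reactants: 30 methyl 3-formyl-4,6-dihydroxy-2,5-dimethylbenzoate
Product: 32 methyl 2,4-dihydroxy-3,5,6-trimethylbenzoate, via benzylic alcohol 31 (not isolated)
Conditions: Et3SiH, CF3CO2H, CH2Cl2, rt
Reagents that add atoms: none
Why: Ionic hydrogenation; the protonated aldehyde takes hydride to give alcohol 31, which ionises to a benzylic cation stabilised as a quinone methide by the ortho and para hydroxyls and takes a second hydride.

Step 15
Reactants: 32 methyl 2,4-dihydroxy-3,5,6-trimethylbenzoate
Product: 33 methyl 2,4-bis(benzyloxy)-3,5,6-trimethylbenzoate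
Conditions: BnBr, K2CO3, Bu4NI (cat.), DMF, 70 °C
Reagents that add atoms: benzyl bromide, BrCc1ccccc1
Why: Williamson benzylation of both phenols; heat and iodide catalysis compensate for the flanking substituents.

Step 16
Reactants: 33 methyl 2,4-bis(benzyloxy)-3,5,6-trimethylbenzoate
Product: 34 2,4-bis(benzyloxy)-3,5,6-trimethylbenzoic acid
Conditions: KOH, DMSO/H2O, 90 °C; then 1 M HCl
Reagents that add atoms: potassium hydroxide, [K+].[OH-]
Why: Saponification of a hindered ester; poorly solvated hydroxide in DMSO at elevated temperature should overcome the two ortho substituents, and the benzyl ethers are stable to base.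

**Union and endgame**

Step 17
Reactants: 27 benzyl 2-(benzyloxy)-6-[(2S)-4-bromo-3-oxobutan-2-yl]-4-methoxy-5-methylbenzoate; 34 2,4-bis(benzyloxy)-3,5,6-trimethylbenzoic acid
Product: 36 (3S)-3-{3-(benzyloxy)-2-[(benzyloxy)carbonyl]-5-methoxy-6-methylphenyl}-2-oxobutyl 2,4-bis(benzyloxy)-3,5,6-trimethylbenzoate, via caesium carboxylate 35 (not isolated)
Conditions: 34, Cs2CO3 (0.5 equiv), DMF, rt; then 27, 0 °C to rt
Reagents that add atoms: none
Why: SN2 O-alkylation of a carboxylate by an α-bromoketone; the bond forms at the primary carbon, so the crowding around the acyl carbon of 35 does not matter, and the carboxylate is too weak a base to enolise C4 appreciably.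

Step 18
Reactants: 36 (3S)-3-{3-(benzyloxy)-2-[(benzyloxy)carbonyl]-5-methoxy-6-methylphenyl}-2-oxobutyl 2,4-bis(benzyloxy)-3,5,6-trimethylbenzoate
Product: 38 [(3R,4S)-3,8-dihydroxy-6-methoxy-4,5-dimethyl-1-oxo-3,4-dihydro-1H-2-benzopyran-3-yl]methyl 2,4-dihydroxy-3,5,6-trimethylbenzoate, via keto acid 37 (not isolated)
Conditions: H2 (1 atm), 10% Pd/C, EtOAc, rt
Reagents that add atoms: none
Why: Catalytic hydrogenolysis removes the three benzyl ethers and the benzyl ester under neutral conditions, and the freed carboxyl of 37 adds to the C3 ketone in a 6-exo-trig closure. C3 is set under thermodynamic control: the hydroxyl goes axial (anomeric effect) and trans to the C4 methyl, which the C5 methyl keeps pseudo-axial, and this is the (3R) anomer.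

## Compound list

1 | 4-methylresorcinol | Cc1ccc(O)cc1O | starting material
2 | N-(2,4-dihydroxy-5-methylbenzylidene)-N-methylmethanaminium chloride | C[N+](C)=Cc1cc(C)c(O)cc1O.[Cl-] | intermediate
3 | 2,4-dihydroxy-5-methylbenzaldehyde | Cc1cc(C=O)c(O)cc1O | intermediate
4 | 2-hydroxy-4-methoxy-5-methylbenzaldehyde | COc1cc(O)c(C=O)cc1C | intermediate
5 | 2-(benzyloxy)-4-methoxy-5-methylbenzaldehyde | COc1cc(OCc2ccccc2)c(C=O)cc1C | intermediate
6 | 2-(benzyloxy)-4-methoxy-5-methylphenyl formate | COc1cc(OCc2ccccc2)c(OC=O)cc1C | intermediate
7 | 2-(benzyloxy)-4-methoxy-5-methylphenol | COc1cc(OCc2ccccc2)c(O)cc1C | intermediate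
8 | 6-(benzyloxy)-2-bromo-4-methoxy-3-methylphenol | COc1cc(OCc2ccccc2)c(O)c(Br)c1C | intermediate
9 | [6-(benzyloxy)-2-bromo-4-methoxy-3-methylphenoxy]trimethylsilane | COc1cc(OCc2ccccc2)c(O[Si](C)(C)C)c(Br)c1C | intermediate
10 | {3-(benzyloxy)-5-methoxy-6-methyl-2-[(trimethylsilyl)oxy]phenyl}lithium | COc1cc(OCc2ccccc2)c(O[Si](C)(C)C)c([Li])c1C | intermediate
11 | lithium 6-(benzyloxy)-4-methoxy-3-methyl-2-(trimethylsilyl)phenolate | [Li+].[O-]c1c(OCc2ccccc2)cc(OC)c(C)c1[Si](C)(C)C | intermediate
12 | 2-(benzyloxy)-4-methoxy-5-methyl-6-(trimethylsilyl)phenyl trifluoromethanesulfonate | COc1cc(OCc2ccccc2)c(OS(=O)(=O)C(F)(F)F)c(c1C)[Si](C)(C)C | intermediate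
13 | dibenzyl malonate | O=C(CC(=O)OCc1ccccc1)OCc1ccccc1 | starting material
14 | 3-(benzyloxy)-5-methoxy-6-methylbenzyne (1,2-didehydrobenzene) | COC1=C(C)C#CC(OCc2ccccc2)=C1 | intermediate
15 | caesium 5,7-bis(benzyloxy)-8-[(benzyloxy)carbonyl]-3-methoxy-2-methylbicyclo[4.2.0]octa-1,3,5-trien-7-olate | [Cs+].COc1cc(OCc2ccccc2)c2c(c1C)C(C(=O)OCc1ccccc1)C2([O-])OCc1ccccc1 | intermediate
16 | benzyl 2-(benzyloxy)-6-[2-(benzyloxy)-2-oxoethyl]-4-methoxy-5-methylbenzoate | COc1cc(OCc2ccccc2)c(C(=O)OCc2ccccc2)c(c1C)CC(=O)OCc1ccccc1 | intermediate
17 | 2-{3-(benzyloxy)-2-[(benzyloxy)carbonyl]-5-methoxy-6-methylphenyl}acetic acid | COc1cc(OCc2ccccc2)c(C(=O)OCc2ccccc2)c(c1C)CC(=O)O | intermediate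
18 | (4S)-4-benzyl-1,3-oxazolidin-2-one | O=C1N[C@@H](Cc2ccccc2)CO1 | starting material
19 | 2-{3-(benzyloxy)-2-[(benzyloxy)carbonyl]-5-methoxy-6-methylphenyl}acetic 2,2-dimethylpropanoic anhydride | COc1cc(OCc2ccccc2)c(C(=O)OCc2ccccc2)c(c1C)CC(=O)OC(=O)C(C)(C)C | intermediate
20 | benzyl 2-(benzyloxy)-6-{2-[(4S)-4-benzyl-2-oxo-1,3-oxazolidin-3-yl]-2-oxoethyl}-4-methoxy-5-methylbenzoate | COc1cc(OCc2ccccc2)c(C(=O)OCc2ccccc2)c(c1C)CC(=O)N1C(=O)OC[C@@H]1Cc1ccccc1 | intermediate
21 | sodium (Z)-enolate of 20 | COc1cc(OCc2ccccc2)c(C(=O)OCc2ccccc2)c(c1C)/C=C(\[O-])N1C(=O)OC[C@@H]1Cc1ccccc1.[Na+] | intermediate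
22 | benzyl 2-(benzyloxy)-6-{(2S)-1-[(4S)-4-benzyl-2-oxo-1,3-oxazolidin-3-yl]-1-oxopropan-2-yl}-4-methoxy-5-methylbenzoate | COc1cc(OCc2ccccc2)c(C(=O)OCc2ccccc2)c(c1C)[C@H](C)C(=O)N1C(=O)OC[C@@H]1Cc1ccccc1 | intermediate
23 | lithium (2S)-2-{3-(benzyloxy)-2-[(benzyloxy)carbonyl]-5-methoxy-6-methylphenyl}propaneperoxoate | COc1cc(OCc2ccccc2)c(C(=O)OCc2ccccc2)c(c1C)[C@H](C)C(=O)O[O-].[Li+] | intermediate
24 | (2S)-2-{3-(benzyloxy)-2-[(benzyloxy)carbonyl]-5-methoxy-6-methylphenyl}propanoic acid | COc1cc(OCc2ccccc2)c(C(=O)OCc2ccccc2)c(c1C)[C@H](C)C(=O)O | intermediate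
25 | (2S)-2-{3-(benzyloxy)-2-[(benzyloxy)carbonyl]-5-methoxy-6-methylphenyl}propanoic 2-methylpropyl carbonic anhydride | COc1cc(OCc2ccccc2)c(C(=O)OCc2ccccc2)c(c1C)[C@H](C)C(=O)OC(=O)OCC(C)C | intermediate
26 | benzyl 2-(benzyloxy)-6-[(2S)-4-diazo-3-oxobutan-2-yl]-4-methoxy-5-methylbenzoate | COc1cc(OCc2ccccc2)c(C(=O)OCc2ccccc2)c(c1C)[C@H](C)C(=O)C=[N+]=[N-] | intermediate
27 | benzyl 2-(benzyloxy)-6-[(2S)-4-bromo-3-oxobutan-2-yl]-4-methoxy-5-methylbenzoate | COc1cc(OCc2ccccc2)c(C(=O)OCc2ccccc2)c(c1C)[C@H](C)C(=O)CBr | intermediate
28 | methyl 2,4-dihydroxy-3,6-dimethylbenzoate | COC(=O)c1c(C)cc(O)c(C)c1O | starting material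
29 | methyl 3-[chloro(methoxy)methyl]-4,6-dihydroxy-2,5-dimethylbenzoate | COC(=O)c1c(C)c(C(Cl)OC)c(O)c(C)c1O | intermediate
30 | methyl 3-formyl-4,6-dihydroxy-2,5-dimethylbenzoate | COC(=O)c1c(C)c(C=O)c(O)c(C)c1O | intermediate
31 | methyl 4,6-dihydroxy-3-(hydroxymethyl)-2,5-dimethylbenzoate | COC(=O)c1c(C)c(CO)c(O)c(C)c1O | intermediate
32 | methyl 2,4-dihydroxy-3,5,6-trimethylbenzoate | COC(=O)c1c(C)c(C)c(O)c(C)c1O | intermediate
33 | methyl 2,4-bis(benzyloxy)-3,5,6-trimethylbenzoate | COC(=O)c1c(C)c(C)c(OCc2ccccc2)c(C)c1OCc1ccccc1 | intermediate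
34 | 2,4-bis(benzyloxy)-3,5,6-trimethylbenzoic acid | OC(=O)c1c(C)c(C)c(OCc2ccccc2)c(C)c1OCc1ccccc1 | intermediate
35 | caesium 2,4-bis(benzyloxy)-3,5,6-trimethylbenzoate | [Cs+].[O-]C(=O)c1c(C)c(C)c(OCc2ccccc2)c(C)c1OCc1ccccc1 | intermediate
36 | (3S)-3-{3-(benzyloxy)-2-[(benzyloxy)carbonyl]-5-methoxy-6-methylphenyl}-2-oxobutyl 2,4-bis(benzyloxy)-3,5,6-trimethylbenzoate | COc1cc(OCc2ccccc2)c(C(=O)OCc2ccccc2)c(c1C)[C@H](C)C(=O)COC(=O)c1c(C)c(C)c(OCc2ccccc2)c(C)c1OCc1ccccc1 | intermediate
37 | 2-{(2S)-4-[(2,4-dihydroxy-3,5,6-trimethylbenzoyl)oxy]-3-oxobutan-2-yl}-6-hydroxy-4-methoxy-3-methylbenzoic acid | COc1cc(O)c(C(=O)O)c(c1C)[C@H](C)C(=O)COC(=O)c1c(C)c(C)c(O)c(C)c1O | intermediate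
38 | [(3R,4S)-3,8-dihydroxy-6-methoxy-4,5-dimethyl-1-oxo-3,4-dihydro-1H-2-benzopyran-3-yl]methyl 2,4-dihydroxy-3,5,6-trimethylbenzoate | COc1cc(O)c2c(c1C)[C@H](C)[C@](O)(COC(=O)c1c(C)c(C)c(O)c(C)c1O)OC2=O | target

## Step count and least certain steps

Total: 18 steps. Longest linear sequence: 14 steps (steps 1 to 12, then 17 and 18). The ring B branch (steps 13 to 16) has 4 steps.

**Step 7 (key step).** The enolate may add at the wrong aryne carbon if the C5 methyl and C6 methoxy groups weaken the polarisation by the C8 benzyloxy group. The aryl anion may also be protonated before acyl transfer, which gives plain α-arylation of 13, and product 16 may be arylated a second time. The fallback sets out from bromophenol 8 and returns at 16, forming the two bonds one after the other by palladium catalysis. Triflation of 8 (Tf2O, pyridine) gives 6-(benzyloxy)-2-bromo-4-methoxy-3-methylphenyl trifluoromethanesulfonate F1. A Reformatsky–Negishi coupling with BrZnCH2CO2Bn under Pd2(dba)3 and P(t-Bu)3, a catalyst that inserts into C–Br before C–OTf, gives benzyl 2-{3-(benzyloxy)-5-methoxy-6-methyl-2-[(trifluoromethanesulfonyl)oxy]phenyl}acetate F2. Benzyloxycarbonylation of the triflate (Pd(OAc)2, 1,3-bis(diphenylphosphino)propane, CO, benzyl alcohol, Et3N, DMF) then gives 16.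

**Step 5.** Bromination may occur in part at the CH between the two ether oxygens, and the electron-rich 4-alkoxyphenol may be oxidised towards a quinone. The fallback sets out from phenol 7 and returns at 12, replacing electrophilic substitution by directed metalation. Isopropyl isocyanate and Et3N give 2-(benzyloxy)-4-methoxy-5-methylphenyl isopropylcarbamate F3. Temporary N-silylation in the same flask (t-BuMe2SiOTf, TMEDA), ortho-lithiation with n-BuLi at −78 °C and Me3SiCl give 2-(benzyloxy)-4-methoxy-5-methyl-6-(trimethylsilyl)phenyl isopropylcarbamate F4. Cleavage with DBU and Et2NH and triflation with PhNTf2 in one pot give 12.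

**Step 10.** The enolate may attack the neighbouring benzyl ester through oxygen. Facial selectivity may be lowered by the twisted, doubly ortho-substituted aryl group. Excess base may epimerise the product. The fallback sets out from diester 16 and returns at 24, replacing auxiliary control by resolution. LiN(SiMe3)2 and MeI give racemic benzyl 2-(benzyloxy)-6-[1-(benzyloxy)-1-oxopropan-2-yl]-4-methoxy-5-methylbenzoate F5. Selective saponification with LiOH gives racemic 2-{3-(benzyloxy)-2-[(benzyloxy)carbonyl]-5-methoxy-6-methylphenyl}propanoic acid F6. Preparative chromatography on a chiral stationary phase separates 24 from (2R)-2-{3-(benzyloxy)-2-[(benzyloxy)carbonyl]-5-methoxy-6-methylphenyl}propanoic acid F7, which can be racemised with base and resolved again.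

**Step 12.** Diazomethane may attack the carbonate carbonyl of 25 and lead to the methyl ester. The activated α-aryl acid may racemise through its enol or ketene. The neighbouring benzyl ester may take part in the activated acyl group. Aqueous HBr may promote cyclisation of the keto ester to an isocoumarin. The fallback sets out from imide 22 and returns at 36, avoiding acid activation and diazomethane. Me3Al and MeONHMe·HCl give the Weinreb amide benzyl 2-(benzyloxy)-4-methoxy-6-{(2S)-1-[methoxy(methyl)amino]-1-oxopropan-2-yl}-5-methylbenzoate F8. Chloromethyllithium generated in its presence (ICH2Cl, MeLi·LiBr, THF, −78 °C) gives benzyl 2-(benzyloxy)-6-[(2S)-4-chloro-3-oxobutan-2-yl]-4-methoxy-5-methylbenzoate F9. Alkylation of caesium carboxylate 35 with F9 (NaI cat., DMF) gives 36.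

**Step 17.** Enolisation of the ketone under the basic conditions may erode the configuration at C4, which is benzylic and α to the carbonyl. The fallback sets out from diazoketone 26 and acid 34 and returns at 36. Step 12 is stopped before the HBr addition and 26 is isolated. Insertion of its carbenoid into the O–H bond of 34 (Rh2(OAc)4 cat., CH2Cl2, rt) forms the same CH2–O bond with no base present.

## Further compounds

F1 | step 7 | 6-(benzyloxy)-2-bromo-4-methoxy-3-methylphenyl trifluoromethanesulfonate | COc1cc(OCc2ccccc2)c(OS(=O)(=O)C(F)(F)F)c(Br)c1C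
F2 | step 7 | benzyl 2-{3-(benzyloxy)-5-methoxy-6-methyl-2-[(trifluoromethanesulfonyl)oxy]phenyl}acetate | COc1cc(OCc2ccccc2)c(OS(=O)(=O)C(F)(F)F)c(c1C)CC(=O)OCc1ccccc1
F3 | step 5 | 2-(benzyloxy)-4-methoxy-5-methylphenyl isopropylcarbamate | COc1cc(OCc2ccccc2)c(OC(=O)NC(C)C)cc1C
F4 | step 5 | 2-(benzyloxy)-4-methoxy-5-methyl-6-(trimethylsilyl)phenyl isopropylcarbamate | COc1cc(OCc2ccccc2)c(OC(=O)NC(C)C)c(c1C)[Si](C)(C)C
F5 | step 10 | racemic benzyl 2-(benzyloxy)-6-[1-(benzyloxy)-1-oxopropan-2-yl]-4-methoxy-5-methylbenzoate | COc1cc(OCc2ccccc2)c(C(=O)OCc2ccccc2)c(c1C)C(C)C(=O)OCc1ccccc1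
F6 | step 10 | racemic 2-{3-(benzyloxy)-2-[(benzyloxy)carbonyl]-5-methoxy-6-methylphenyl}propanoic acid | COc1cc(OCc2ccccc2)c(C(=O)OCc2ccccc2)c(c1C)C(C)C(=O)O
F7 | step 10 | (2R)-2-{3-(benzyloxy)-2-[(benzyloxy)carbonyl]-5-methoxy-6-methylphenyl}propanoic acid | COc1cc(OCc2ccccc2)c(C(=O)OCc2ccccc2)c(c1C)[C@@H](C)C(=O)O
F8 | step 12 | benzyl 2-(benzyloxy)-4-methoxy-6-{(2S)-1-[methoxy(methyl)amino]-1-oxopropan-2-yl}-5-methylbenzoate | COc1cc(OCc2ccccc2)c(C(=O)OCc2ccccc2)c(c1C)[C@H](C)C(=O)N(C)OC
F9 | step 12 | benzyl 2-(benzyloxy)-6-[(2S)-4-chloro-3-oxobutan-2-yl]-4-methoxy-5-methylbenzoate | COc1cc(OCc2ccccc2)c(C(=O)OCc2ccccc2)c(c1C)[C@H](C)C(=O)CCl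
F0 | step 17 | none | none
A1 | alternative 1 | benzyl (4E)-2-diazo-4-methyl-3-oxohex-4-enoate | C/C=C(\C)C(=O)C(=[N+]=[N-])C(=O)OCc1ccccc1
A2 | alternative 1 | triisopropyl(prop-1-yn-1-yloxy)silane | CC#CO[Si](C(C)C)(C(C)C)C(C)C
A3 | alternative 1 | benzyl 4-hydroxy-3,5,6-trimethyl-2-(triisopropylsilyloxy)benzoate | Cc1c(C)c(C(=O)OCc2ccccc2)c(O[Si](C(C)C)(C(C)C)C(C)C)c(C)c1O
A4 | alternative 2 | [(3S)-7-(benzyloxy)-2-hydroxy-5-methoxy-3,4-dimethyl-1-oxo-2,3-dihydro-1H-inden-2-yl]methyl 2,4-bis(benzyloxy)-3,5,6-trimethylbenzoate (either C2 epimer) | COc1cc(OCc2ccccc2)c2c(c1C)[C@H](C)C(O)(COC(=O)c1c(C)c(C)c(OCc3ccccc3)c(C)c1OCc1ccccc1)C2=O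
A5 | alternative 2 | [(3R,4S)-8-(benzyloxy)-3-hydroxy-6-methoxy-4,5-dimethyl-1-oxo-3,4-dihydro-1H-2-benzopyran-3-yl]methyl 2,4-bis(benzyloxy)-3,5,6-trimethylbenzoate | COc1cc(OCc2ccccc2)c2c(c1C)[C@H](C)[C@](O)(COC(=O)c1c(C)c(C)c(OCc3ccccc3)c(C)c1OCc1ccccc1)OC2=O
A6 | alternative 3 | [(1,3-dimethoxypenta-1,3-dien-1-yl)oxy]trimethylsilane | COC(O[Si](C)(C)C)=CC(OC)=CC
A7 | alternative 3 | benzyl (4S)-4-[(4R)-2,2-dimethyl-1,3-dioxolan-4-yl]pent-2-ynoate | O=C(OCc1ccccc1)C#C[C@H](C)[C@@H]1COC(C)(C)O1
A8 | alternative 3 | benzyl 6-{(1S)-1-[(4R)-2,2-dimethyl-1,3-dioxolan-4-yl]ethyl}-2-hydroxy-4-methoxy-5-methylbenzoate | COc1cc(O)c(C(=O)OCc2ccccc2)c(c1C)[C@H](C)[C@@H]1COC(C)(C)O1
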